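Ring B with its C(CH3)=CH appendage is a p-menthane, so (S)-limonene supplies ten carbons and the ring CH stereocentre. The C1 carbinol and the C2 bromide of ring B are cis, which anti addition to the limonene alkene cannot give. The C1=C2 bond is therefore cut to a keto aldehyde, the aldehyde becomes CHBr2, and SmI2 re-closes ring B between C1 and C2. One operation forms the ring, both stereocentres and the bromohydrin, exploiting that the C4 side chain, the C2 bromine and the C1 methyl can all sit equatorial in a chair. Hydroformylation–dehydrogenation then gives an enal; asymmetric allylboration with a cyclohexadienylmethyl boronate installs ring A, the last two stereocentres and the exocyclic methylene.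

Key step: step 4

Remark: ring B is numbered as a cyclohexanol (C1 carbinol carbon, C2 CHBr, C4 the carbon that bears the side chain). Compounds 2 and 8 are carried as mixtures at centres that are destroyed in steps 2 and 6.

Step 1
Reactants: 1 (S)-(−)-limonene
Product: 2 (4S)-1-methyl-4-(prop-1-en-2-yl)-7-oxabicyclo[4.1.0]heptane ((S)-limonene 1,2-oxide, both epoxide diastereomers)
Conditions: mCPBA (1.0 equiv), NaHCO3, CH2Cl2, 0 °C
Reagents that add atoms: mCPBA, O=C(OO)c1cccc(Cl)c1
Why: Prilezhaev epoxidation picks the electron-richer trisubstituted ring alkene over the 1,1-disubstituted isopropenyl group, and the facial mixture at the epoxide does not matter because both epoxide carbons become carbonyl carbons in step 2.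

Step 2
Reactants: 2 (S)-limonene 1,2-oxide
Product: 3 (3S)-6-oxo-3-(prop-1-en-2-yl)heptanal
Conditions: H5IO6 (1.1 equiv), THF/H2O, 0 °C → rt
Reagents that add atoms: water, O
Why: periodic acid hydrolyses the epoxide to the vicinal diol and cleaves it in the same flask (Malaprade glycol cleavage), which opens ring B between C1 and C2 and leaves the C4 stereocentre, not α to either carbonyl, untouched.

Step 3
Reactants: 3 (3S)-6-oxo-3-(prop-1-en-2-yl)heptanal
Product: 4 (5S)-7,7-dibromo-5-(prop-1-en-2-yl)heptan-2-one
Conditions: P(OPh)3 (1.05 equiv), Br2 (1.05 equiv), CH2Cl2, −78 °C; then Et3N (1.2 equiv) and 3, −78 → 0 °C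
Reagents that add atoms: bromine, BrBr
Why: deoxygenative geminal dibromination of an aldehyde by triphenyl phosphite dibromide (O-phosphonium formation, then two bromide substitutions, driven by the P=O bond) should take the aldehyde ahead of the less electrophilic methyl ketone when the reagent is limiting, cold and buffered, and it leaves no free HBr or Br2 to add to the alkene.

Step 4
Reactants: 4 (5S)-7,7-dibromo-5-(prop-1-en-2-yl)heptan-2-one
Product: 7 (1R,2S,4S)-2-bromo-1-methyl-4-(prop-1-en-2-yl)cyclohexan-1-ol, via α-bromoalkylsamarium carbenoid 5 (not isolated), via samarium alkoxide 6 (not isolated)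
Conditions: SmI2 (2.2 equiv, 0.1 M in THF) added to 4 in THF, −78 → 0 °C, no HMPA, no proton source; then 0.1 M aqueous HCl, 0 °C
Reagents that add atoms: none
Why: Proposed new method: SmI2 reduces the geminal dibromide by two single-electron transfers to the α-bromoalkylsamarium carbenoid 5, whose carbanionic carbon adds to the tethered methyl ketone to give the samarium alkoxide 6 of the cis bromohydrin; the closest known reaction types are the SmI2-promoted halomethylation of ketones with geminal dihalides and the SmI2 Barbier cyclisation of ω-halo ketones, which have not been combined in a ring closure of a 1,1-dibromoalkyl ketone. Ring B closes in the 6-exo-trig mode (attack on the carbonyl carbon, oxygen outside the ring) through a chair in which the isopropenyl group at C4 is equatorial. At C2 the carbenoid carbon is configurationally labile, so its configuration is fixed only in this chair, where bromine should take the equatorial site, cis to the C4 substituent. At C1 the samarium bridges the carbanion carbon and the carbonyl oxygen in a four-centre array and the ketone methyl should prefer the equatorial site, which puts the oxygen axial and cis to bromine. The step needs reduction of the C–Br bonds ahead of the ketone, secured by the much easier reduction of a 1,1-dibromide in THF without HMPA or a proton source, and it needs the alkene to stay out, secured because the radical and the carbenoid can reach it only in 4-exo or 5-endo modes.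

Step 5
Reactants: 7 (1R,2S,4S)-2-bromo-1-methyl-4-(prop-1-en-2-yl)cyclohexan-1-ol
Product: 8 3-[(1S,3S,4R)-3-bromo-4-hydroxy-4-methylcyclohexyl]butanal (both epimers at C3 of the chain)
Conditions: Rh(acac)(CO)2 (1 mol %), P(O-2,4-tBu2C6H3)3 (4 mol %), CO/H2 (1:1, 20 bar), toluene, 80 °C
Reagents that add atoms: carbon monoxide, [C-]#[O+]
Why: rhodium-catalysed hydroformylation of a 1,1-disubstituted alkene places the formyl group on the terminal CH2 only, since no quaternary carbon is formed, and the neutral conditions leave the bromohydrin alone; the new chain methine forms as a mixture that is erased in step 6.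

Step 6
Reactants: 8 3-[(1S,3S,4R)-3-bromo-4-hydroxy-4-methylcyclohexyl]butanal
Product: 9 (2E)-3-[(1S,3S,4R)-3-bromo-4-hydroxy-4-methylcyclohexyl]but-2-enal
Conditions: IBX (1.5 equiv), DMSO/fluorobenzene (1:2), 65 °C; the minor Z isomer is removed by chromatography
Reagents that add atoms: none
Why: IBX-mediated α,β-dehydrogenation of the aldehyde through its enol gives the conjugated trisubstituted enal, and equilibration under the warm, mildly acidic conditions should favour the E isomer, in which the formyl group is cis to the small methyl and not to ring B; the tertiary alcohol and the secondary bromide are inert to IBX.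

Step 7
Reactants: 10 triethyl phosphonoacetate
Product: 11 ethyl 2-(diethoxyphosphoryl)pent-4-enoate
Conditions: NaH (1.0 equiv), THF, 0 °C; allyl bromide (0.9 equiv), 0 °C → rt
Reagents that add atoms: allyl bromide, C=CCBr
Why: SN2 C-alkylation of the stabilised phosphonoacetate carbanion by a reactive allylic halide, with a deficit of the halide to limit double alkylation.

Step 8
Reactants: 12 2,2-dimethylbut-3-en-1-ol; 11 ethyl 2-(diethoxyphosphoryl)pent-4-enoate
Product: 14 ethyl (2E)-4,4-dimethyl-2-(prop-2-en-1-yl)hexa-2,5-dienoate, via 2,2-dimethylbut-3-enal 13 (not isolated)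
Conditions: (COCl)2, DMSO, Et3N, CH2Cl2, −78 → 0 °C, aqueous wash, the dried solution of 13 used without concentration; 11, NaH, THF, 0 °C → rt
Reagents that add atoms: none
Why: Swern oxidation gives the volatile, non-enolisable aldehyde, and the Horner–Wadsworth–Emmons reaction of the α-substituted phosphonate with this α-quaternary aldehyde should give the E ester (ester trans to the bulky tertiary group), the geometry that holds the allyl and vinyl arms cis for ring closure.

Step 9
Reactants: 14 ethyl (2E)-4,4-dimethyl-2-(prop-2-en-1-yl)hexa-2,5-dienoate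
Product: 15 ethyl 3,3-dimethylcyclohexa-1,4-diene-1-carboxylate
Conditions: second-generation Grubbs catalyst (H2IMes)(PCy3)Cl2Ru=CHPh (2 mol %), CH2Cl2 (0.01 M), 40 °C
Reagents that add atoms: none
Why: ring-closing metathesis of the two monosubstituted alkenes closes the six-membered ring (helped by the gem-dimethyl group) with loss of ethene, while the trisubstituted acrylate alkene is inert and the quaternary carbon blocks aromatisation of the skipped diene.

Step 10
Reactants: 15 ethyl 3,3-dimethylcyclohexa-1,4-diene-1-carboxylate
Product: 16 (3,3-dimethylcyclohexa-1,4-dien-1-yl)methanol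
Conditions: i-Bu2AlH (2.2 equiv), CH2Cl2, −78 °C; Rochelle salt work-up
Reagents that add atoms: none
Why: 1,2-reduction of the conjugated ester by i-Bu2AlH gives the allylic alcohol without touching either ring alkene.

Step 11
Reactants: 16 (3,3-dimethylcyclohexa-1,4-dien-1-yl)methanol
Product: 17 2-[(3,3-dimethylcyclohexa-1,4-dien-1-yl)methyl]-4,4,5,5-tetramethyl-1,3,2-dioxaborolane
Conditions: B2pin2 (1.2 equiv), Pd(MeCN)4(BF4)2 (5 mol %), TsOH (5 mol %), DMSO/MeOH (1:1), 40 °C
Reagents that add atoms: bis(pinacolato)diboron, CC1(C)OB(OC1(C)C)B1OC(C)(C)C(C)(C)O1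
Why: palladium-catalysed borylation of an allylic alcohol through a π-allylpalladium intermediate delivers boron to the unhindered CH2 terminus (the other terminus is neopentylic), and the ring fixes the alkene geometry so that CH2B is trans to the CMe2 carbon.

Step 12
Reactants: 9 (2E)-3-[(1S,3S,4R)-3-bromo-4-hydroxy-4-methylcyclohexyl]but-2-enal; 17 2-[(3,3-dimethylcyclohexa-1,4-dien-1-yl)methyl]-4,4,5,5-tetramethyl-1,3,2-dioxaborolane
Product: 19 (1R,2S,4S)-2-bromo-4-[(2E,4R)-4-[(1R)-2,2-dimethyl-6-methylidenecyclohex-3-en-1-yl]-4-hydroxybut-2-en-2-yl]-1-methylcyclohexan-1-ol, via pinacol borate ester 18 (not isolated)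
Conditions: (S)-TRIP ((S)-3,3'-bis(2,4,6-triisopropylphenyl)-1,1'-binaphthyl-2,2'-diyl hydrogen phosphate, 10 mol %), 4 Å molecular sieves, toluene, −30 → 0 °C; then aqueous NaHCO3 work-up
Reagents that add atoms: none
Why: chiral-phosphoric-acid-catalysed allylboration through a closed chair (Zimmerman–Traxler) transition state, in which SE2' attack by the ring γ-carbon creates the exocyclic methylene, the E-disposed CMe2 carbon gives the anti relationship between the new carbinol and the ring A methine, and the (S)-acid (chosen because the accepted model has the (R)-acid deliver allyl to the Re face of aldehydes) should direct attack to the Si face of the enal to give the R carbinol and with it the R methine; 1,2-addition leaves the E alkene, the bromide and the tertiary alcohol untouched.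

Compound list
1 | (S)-(−)-limonene, (4S)-1-methyl-4-(prop-1-en-2-yl)cyclohex-1-ene | C=C(C)[C@H]1CCC(C)=CC1 | starting material
2 | (4S)-1-methyl-4-(prop-1-en-2-yl)-7-oxabicyclo[4.1.0]heptane, both epoxide diastereomers | C=C(C)[C@H]1CCC2(C)OC2C1 | intermediate
3 | (3S)-6-oxo-3-(prop-1-en-2-yl)heptanal | C=C(C)[C@H](CC=O)CCC(C)=O | intermediate
4 | (5S)-7,7-dibromo-5-(prop-1-en-2-yl)heptan-2-one | C=C(C)[C@H](CC(Br)Br)CCC(C)=O | intermediate
5 | α-bromoalkylsamarium diiodide carbenoid from 4 (trivalent samarium, C–Sm centre labile) | C=C(C)[C@H](CC(Br)[Sm](I)I)CCC(C)=O | intermediate (not isolated)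
6 | samarium diiodide alkoxide of 7 | C=C(C)[C@H]1CC[C@@](C)(O[Sm](I)I)[C@@H](Br)C1 | intermediate (not isolated)
7 | (1R,2S,4S)-2-bromo-1-methyl-4-(prop-1-en-2-yl)cyclohexan-1-ol | C=C(C)[C@H]1CC[C@@](C)(O)[C@@H](Br)C1 | intermediate
8 | 3-[(1S,3S,4R)-3-bromo-4-hydroxy-4-methylcyclohexyl]butanal, both chain epimers | O=CCC(C)[C@H]1CC[C@@](C)(O)[C@@H](Br)C1 | intermediate
9 | (2E)-3-[(1S,3S,4R)-3-bromo-4-hydroxy-4-methylcyclohexyl]but-2-enal | O=C/C=C(\C)[C@H]1CC[C@@](C)(O)[C@@H](Br)C1 | intermediate
10 | triethyl phosphonoacetate | CCOC(=O)CP(=O)(OCC)OCC | starting material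
11 | ethyl 2-(diethoxyphosphoryl)pent-4-enoate | CCOC(=O)C(CC=C)P(=O)(OCC)OCC | intermediate
12 | 2,2-dimethylbut-3-en-1-ol | C=CC(C)(C)CO | starting material
13 | 2,2-dimethylbut-3-enal | C=CC(C)(C)C=O | intermediate (not isolated)
14 | ethyl (2E)-4,4-dimethyl-2-(prop-2-en-1-yl)hexa-2,5-dienoate | CCOC(=O)/C(CC=C)=C/C(C)(C)C=C | intermediate
15 | ethyl 3,3-dimethylcyclohexa-1,4-diene-1-carboxylate | CCOC(=O)C1=CC(C)(C)C=CC1 | intermediate
16 | (3,3-dimethylcyclohexa-1,4-dien-1-yl)methanol | OCC1=CC(C)(C)C=CC1 | intermediate
17 | 2-[(3,3-dimethylcyclohexa-1,4-dien-1-yl)methyl]-4,4,5,5-tetramethyl-1,3,2-dioxaborolane | CC1(C)C=CCC(CB2OC(C)(C)C(C)(C)O2)=C1 | intermediate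
18 | pinacol borate ester of 19 (boron on the secondary carbinol oxygen) | C=C1CC=CC(C)(C)[C@@H]1[C@H](OB1OC(C)(C)C(C)(C)O1)/C=C(\C)[C@H]1CC[C@@](C)(O)[C@@H](Br)C1 | intermediate (not isolated)
19 | (1R,2S,4S)-2-bromo-4-[(2E,4R)-4-[(1R)-2,2-dimethyl-6-methylidenecyclohex-3-en-1-yl]-4-hydroxybut-2-en-2-yl]-1-methylcyclohexan-1-ol | C=C1CC=CC(C)(C)[C@@H]1[C@H](O)/C=C(\C)[C@H]1CC[C@@](C)(O)[C@@H](Br)C1 | target

Total step count: 12. Longest linear sequence: 7 steps (steps 1–6 and 12); the boronate arm takes 5 steps (steps 7–11).

Steps most likely to fail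

Step 4 (proposed new method). The carbenoid may lose bromide by α-elimination and hydride shift to a terminal alkene, or be protonated before it adds. The ketone may also be reduced in competition, or the chair may close with oxygen instead of methyl equatorial, giving the wrong relative configuration at C1 and C2. The fallback uses known chemistry, sets out from 2 and comes back at 7; it keeps the limonene ring intact and sets C2 by inversion instead of ring closure. Acid-catalysed hydrolysis (dilute HClO4, THF/H2O, 0 °C) should take both epoxide diastereomers to the trans-diaxial diol (1R,2R,4S)-1-methyl-4-(prop-1-en-2-yl)cyclohexane-1,2-diol F1. SO2Cl2 and Et3N (CH2Cl2, −78 °C) convert it into the trans-fused cyclic sulfate of F1 F2. LiBr (THF, rt → 50 °C) opens the sulfate at the secondary carbon with inversion to lithium (1R,2S,4S)-2-bromo-1-methyl-4-(prop-1-en-2-yl)cyclohexyl sulfate F3. Hydrolysis of the sulfate monoester (catalytic H2SO4, THF/H2O) then gives 7.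

Step 12. Allyl transfer may be slow because the attacking ring carbon sits next to the quaternary CMe2 carbon, so that protodeboronation or uncatalysed background addition erodes facial control. The fallback sets out from 16 (with 9) and comes back at 19. PBr3 (Et2O, 0 °C) gives 1-(bromomethyl)-3,3-dimethylcyclohexa-1,4-diene F4. An asymmetric Nozaki–Hiyama–Kishi allylation of 9 with F4 (CrCl2, a chiral oxazoline–sulfonamide ligand, Et3N, THF, rt; aqueous work-up) then uses the more nucleophilic allylchromium species (trivalent chromium), which adds through its γ-carbon with anti selectivity.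

Step 6. Geometric control may be incomplete (E/Z mixture), and over-oxidation to a dienal is possible. The fallback sets out from 7 and comes back at 9. Ozonolysis (O3, CH2Cl2/MeOH, −78 °C; Me2S) gives 1-[(1S,3S,4R)-3-bromo-4-hydroxy-4-methylcyclohexyl]ethan-1-one F5. Horner–Wadsworth–Emmons olefination with 10 (NaH, THF, 0 °C → rt; the equatorial C–Br is not antiperiplanar to the axial C–O, so epoxide closure is not available) gives ethyl (2E)-3-[(1S,3S,4R)-3-bromo-4-hydroxy-4-methylcyclohexyl]but-2-enoate F6. Reduction with i-Bu2AlH (CH2Cl2, −78 °C) gives (2E)-3-[(1S,3S,4R)-3-bromo-4-hydroxy-4-methylcyclohexyl]but-2-en-1-ol F7, and MnO2 (CH2Cl2, rt) oxidises it to 9.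

Further compounds
F1 | step 4 | (1R,2R,4S)-1-methyl-4-(prop-1-en-2-yl)cyclohexane-1,2-diol | C=C(C)[C@H]1CC[C@@](C)(O)[C@H](O)C1
F2 | step 4 | cyclic sulfate of F1 (trans-fused 1,3,2-dioxathiolane 2,2-dioxide) | C=C(C)[C@H]1CC[C@@]2(C)OS(=O)(=O)O[C@@H]2C1
F3 | step 4 | lithium (1R,2S,4S)-2-bromo-1-methyl-4-(prop-1-en-2-yl)cyclohexyl sulfate | C=C(C)[C@H]1CC[C@@](C)(OS(=O)(=O)[O-])[C@@H](Br)C1.[Li+]
F4 | step 12 | 1-(bromomethyl)-3,3-dimethylcyclohexa-1,4-diene | BrCC1=CC(C)(C)C=CC1
F5 | step 6 | 1-[(1S,3S,4R)-3-bromo-4-hydroxy-4-methylcyclohexyl]ethan-1-one | CC(=O)[C@H]1CC[C@@](C)(O)[C@@H](Br)C1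
F6 | step 6 | ethyl (2E)-3-[(1S,3S,4R)-3-bromo-4-hydroxy-4-methylcyclohexyl]but-2-enoate | CCOC(=O)/C=C(\C)[C@H]1CC[C@@](C)(O)[C@@H](Br)C1
F7 | step 6 | (2E)-3-[(1S,3S,4R)-3-bromo-4-hydroxy-4-methylcyclohexyl]but-2-en-1-ol | OC/C=C(\C)[C@H]1CC[C@@](C)(O)[C@@H](Br)C1
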